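**Retrosynthetic overview**

1. The target is a trans-(1R,6R)-cyclohex-3-ene: C1 carries the 2,4-dihydroxy-6-methoxybenzoyl group, C6 the phenyl ring, C4 the 4-methylpent-3-enyl chain. The two MOM ethers come off last; before that the C6–phenyl bond is made by rhodium-catalysed asymmetric conjugate addition of PhB(OH)2, and C1 (α to the aryl ketone, epimerisable) is set trans by equilibration.
2. Feature used: the ring alkene C3=C4 is flanked by two CH2 groups (C2, C5) and lies across the ring from the C1–C6 bond. With C1=C6 as an enone the ring is a 1,4-disubstituted cyclohexa-1,4-diene, the [4+2] adduct of a terminal alkyne (C3, C4) and a 2-aroylbuta-1,3-diene (C2, C1, C6, C5).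
3. Key disconnection: bonds C2–C3 and C4–C5, made together by cobalt-catalysed cycloaddition of 6-methylhept-5-en-1-yne with the 2-aroyl diene.
4. The diene comes from 2,4-dihydroxy-6-methoxybenzaldehyde (MOM protection, indium-mediated butadien-2-ylation, MnO2); the alkyne from 5-bromo-2-methylpent-2-ene and lithium acetylide.
5. Ring order: only the cyclohexene ring is built (in the key step); both benzene rings are bought in.

Key step: step 5

Assumption: the sense of induction in step 6 is assigned by analogy with (E)-configured acyclic enones and would be checked on the first run, the antipodal ligand being used if it proves opposite.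

**Route**

Step 1
Reactants: 1 5-bromo-2-methylpent-2-ene; 2 lithium acetylide–ethylenediamine complex (LiC≡CH·H2NCH2CH2NH2)
Product: 3 6-methylhept-5-en-1-yne
Conditions: DMSO, 10 to 20 °C
Reagents that add atoms: none
Why: SN2 alkylation of the acetylide by an unhindered primary homoallylic bromide in DMSO is the standard terminal-alkyne synthesis, and no stereocentre is formed.

Step 2
Reactants: 4 2,4-dihydroxy-6-methoxybenzaldehyde
Product: 5 2-methoxy-4,6-bis(methoxymethoxy)benzaldehyde
Conditions: NaH, MOMCl, DMF, 0 to 20 °C
Reagents that add atoms: chloromethyl methyl ether (MOMCl), COCCl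
Why: Williamson-type O-alkylation of both phenoxides (NaH also deprotonates the chelated ortho-hydroxyl) masks the phenols as base-stable MOM acetals for the organometallic steps, and no stereocentre is formed.

Step 3
Reactants: 5 2-methoxy-4,6-bis(methoxymethoxy)benzaldehyde; 6 1,4-dibromobut-2-yne
Product: 7 1-[2-methoxy-4,6-bis(methoxymethoxy)phenyl]-2-methylidenebut-3-en-1-ol (racemic)
Conditions: In (powder), THF/H2O, 20 °C; NaHCO3 work-up
Reagents that add atoms: none
Why: This is the indium-mediated Barbier-type 1,3-butadien-2-ylation of aldehydes, in which the propargylic indium species adds to the aldehyde with transposition and reduction of the second C–Br bond followed by protonation unveils the 2-substituted buta-1,3-diene; the carbinol centre forms racemic and is erased in step 4.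

Step 4
Reactants: 7 1-[2-methoxy-4,6-bis(methoxymethoxy)phenyl]-2-methylidenebut-3-en-1-ol
Product: 8 1-[2-methoxy-4,6-bis(methoxymethoxy)phenyl]-2-methylidenebut-3-en-1-one
Conditions: activated MnO2, CH2Cl2, 0 °C; filtered, dried, solution used at once
Reagents that add atoms: none
Why: MnO2 oxidation of a doubly activated (benzylic and allylic) secondary alcohol proceeds under neutral heterogeneous conditions, and the dimerisation-prone 2-aroyl diene is kept cold and dilute in the solvent of the next step.

Step 5
Reactants: 8 1-[2-methoxy-4,6-bis(methoxymethoxy)phenyl]-2-methylidenebut-3-en-1-one; 3 6-methylhept-5-en-1-yne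
Product: 9 [2-methoxy-4,6-bis(methoxymethoxy)phenyl][4-(4-methylpent-3-en-1-yl)cyclohexa-1,4-dien-1-yl]methanone
Conditions: CoBr2(dppe) (10 mol %; dppe = 1,2-bis(diphenylphosphino)ethane), Zn, ZnI2 (20 mol % each), 3 (2 equiv), CH2Cl2, 20 °C, slow addition of 8
Reagents that add atoms: none
Why: Zn reduces CoBr2(dppe) and ZnI2 abstracts bromide to give a cationic monovalent cobalt–dppe species that binds the s-cis diene and the alkyne; oxidative cyclisation to an allyl–vinyl cobaltacycle and C–C reductive elimination then join the diene CH2 next to the aroyl-bearing carbon to the alkyne CH and the other diene CH2 to the chain-bearing alkyne carbon. The closest known reaction type is the cobalt-catalysed neutral Diels–Alder reaction of unactivated terminal alkynes with 2-substituted buta-1,3-dienes, which gives 1,4-disubstituted cyclohexa-1,4-dienes. The one ring built in the route, the six-membered carbocycle, is closed in an intermolecular [4+2] mode by these two bonds. No stereocentre is formed; the step instead fixes the trisubstituted ring alkene at the former alkyne carbons and leaves the inner diene carbons as an aroyl enone for the stereo-setting step 6. The selectivity needed is regiochemical (1,4 against 1,3 placement of aroyl group and chain); it is secured by the dppe ligand together with the substrate pattern, a diene substituted only at C2 by a bulky 2,6-disubstituted aroyl group and a terminal alkyne, which keeps the two substituents apart in the cobaltacycle. Chemoselectivity rests on the inertness of the trisubstituted chain alkene towards this catalyst and on the low stationary concentration of 8, so that cycloaddition should outrun Diels–Alder dimerisation of the dienone.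

Step 6
Reactants: 9 [2-methoxy-4,6-bis(methoxymethoxy)phenyl][4-(4-methylpent-3-en-1-yl)cyclohexa-1,4-dien-1-yl]methanone; 10 phenylboronic acid
Product: 12 [2-methoxy-4,6-bis(methoxymethoxy)phenyl][(1R,6R)-4-(4-methylpent-3-en-1-yl)-6-phenylcyclohex-3-en-1-yl]methanone, via cis-(1S,6R) epimer 11 (not isolated)
Conditions: [Rh(OH)(cod)]2 (1.5 mol %), (S)-BINAP (3.3 mol %), PhB(OH)2 (3 equiv), dioxane/H2O 10:1, 40 °C; then NaOMe (cat.), MeOH, 50 °C
Reagents that add atoms: none
Why: In this Hayashi–Miyaura reaction (rhodium-catalysed asymmetric 1,4-addition of an arylboronic acid to an enone) the phenylrhodium–(S)-BINAP species inserts the enone C=C and delivers phenyl to the Re face of the β-carbon under ligand control to set C6 as R, hydrolysis of the rhodium enolate gives the C1 epimers, and NaOMe funnels them through the enolate to the diequatorial trans (1R,6R) ketone under thermodynamic control.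

Step 7
Reactants: 12 [2-methoxy-4,6-bis(methoxymethoxy)phenyl][(1R,6R)-4-(4-methylpent-3-en-1-yl)-6-phenylcyclohex-3-en-1-yl]methanone
Product: 13 (2,4-dihydroxy-6-methoxyphenyl)[(1R,6R)-4-(4-methylpent-3-en-1-yl)-6-phenylcyclohex-3-en-1-yl]methanone (CNP0142503.1)
Conditions: conc. HCl (cat.), MeOH, 40 °C
Reagents that add atoms: none
Why: Acid-catalysed acetal exchange with methanol removes both aryl MOM ethers at an acid strength that trisubstituted alkenes should tolerate, and C1 stays in its thermodynamic trans configuration even if it enolises.

**Compound list**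

1 | 5-bromo-2-methylpent-2-ene | CC(C)=CCCBr | starting material
2 | lithium acetylide–ethylenediamine complex | [Li+].[C-]#C.NCCN | starting material
3 | 6-methylhept-5-en-1-yne | C#CCCC=C(C)C | intermediate
4 | 2,4-dihydroxy-6-methoxybenzaldehyde | COc1cc(O)cc(O)c1C=O | starting material
5 | 2-methoxy-4,6-bis(methoxymethoxy)benzaldehyde | COc1cc(OCOC)cc(OCOC)c1C=O | intermediate
6 | 1,4-dibromobut-2-yne | BrCC#CCBr | starting material
7 | 1-[2-methoxy-4,6-bis(methoxymethoxy)phenyl]-2-methylidenebut-3-en-1-ol (racemic) | COc1cc(OCOC)cc(OCOC)c1C(O)C(=C)C=C | intermediate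
8 | 1-[2-methoxy-4,6-bis(methoxymethoxy)phenyl]-2-methylidenebut-3-en-1-one | COc1cc(OCOC)cc(OCOC)c1C(=O)C(=C)C=C | intermediate
9 | [2-methoxy-4,6-bis(methoxymethoxy)phenyl][4-(4-methylpent-3-en-1-yl)cyclohexa-1,4-dien-1-yl]methanone | COc1cc(OCOC)cc(OCOC)c1C(=O)C1=CCC(CCC=C(C)C)=CC1 | intermediate
10 | phenylboronic acid | OB(O)c1ccccc1 | starting material
11 | [2-methoxy-4,6-bis(methoxymethoxy)phenyl][(1S,6R)-4-(4-methylpent-3-en-1-yl)-6-phenylcyclohex-3-en-1-yl]methanone (cis epimer, not isolated) | COc1cc(OCOC)cc(OCOC)c1C(=O)[C@H]1CC=C(CCC=C(C)C)C[C@H]1c1ccccc1 | intermediate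
12 | [2-methoxy-4,6-bis(methoxymethoxy)phenyl][(1R,6R)-4-(4-methylpent-3-en-1-yl)-6-phenylcyclohex-3-en-1-yl]methanone | COc1cc(OCOC)cc(OCOC)c1C(=O)[C@@H]1CC=C(CCC=C(C)C)C[C@H]1c1ccccc1 | intermediate
13 | (2,4-dihydroxy-6-methoxyphenyl)[(1R,6R)-4-(4-methylpent-3-en-1-yl)-6-phenylcyclohex-3-en-1-yl]methanone | COc1cc(O)cc(O)c1C(=O)[C@@H]1CC=C(CCC=C(C)C)C[C@H]1c1ccccc1 | target

**Step count**

Total steps: 7. Longest linear sequence: 6 steps (4 to 13, steps 2 to 7); step 1 is a one-step side branch.

**Steps most likely to fail**

Step 5. The 2-aroyl diene 8 may dimerise by Diels–Alder reaction, or be held on cobalt through its carbonyl group, faster than it enters the cobalt-bound cycloaddition; the 1,4-orientation may also erode because the diene is electron-poor. The fallback sets out from 7 and returns at 9. It builds the ring one oxidation level lower, where the diene is an ordinary 2-alkyl-type butadiene of the best-precedented class, and unveils the ketone afterwards. Carbinol 7 is silylated (TBSOTf, 2,6-lutidine, CH2Cl2, −78 °C) to tert-butyl({1-[2-methoxy-4,6-bis(methoxymethoxy)phenyl]-2-methylidenebut-3-en-1-yl}oxy)dimethylsilane F1. The same CoBr2(dppe)/Zn/ZnI2 cycloaddition with alkyne 3 should give the silyl ether of the cyclohexa-1,4-dienyl carbinol F2. TBAF in THF frees [2-methoxy-4,6-bis(methoxymethoxy)phenyl][4-(4-methylpent-3-en-1-yl)cyclohexa-1,4-dien-1-yl]methanol F3, and MnO2 in CH2Cl2 oxidises it to 9.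

Step 6. Insertion of the hindered trisubstituted enone into the phenyl–rhodium bond may be slow, so that protodeboronation consumes the boronic acid; the skipped ring alkene may migrate into conjugation before addition; or phenyl may be delivered with low or opposite facial preference. The fallback sets out from 9 and returns at 12. Copper-mediated 1,4-addition of PhMgBr (CuBr·SMe2, TMSCl, THF, −78 °C), hydrolysis of the silyl enol ether and NaOMe equilibration should give the racemic trans ketone, that is 12 together with its mirror image, the (1S,6S) enantiomer of 12 F4. Preparative chromatography on a chiral stationary phase then separates 12 from it.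

Step 3. Barbier addition to the hindered, electron-rich aldehyde may be sluggish, so that reductive elimination of the dibromide to butatriene and its oligomers uses up the reagent; the very electron-rich benzylic carbinol may also ionise during work-up. The fallback sets out from 5 and returns at 7. Ethynylmagnesium bromide in THF adds to 5 to give 1-[2-methoxy-4,6-bis(methoxymethoxy)phenyl]prop-2-yn-1-ol F5. Cross enyne metathesis with ethylene (1 atm, second-generation Grubbs catalyst RuCl2(=CHPh)(H2IMes)(PCy3), CH2Cl2, 40 °C) converts the alkyne into the 2-substituted buta-1,3-diene 7.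

**Further compounds**

F1 | step 5 | tert-butyl({1-[2-methoxy-4,6-bis(methoxymethoxy)phenyl]-2-methylidenebut-3-en-1-yl}oxy)dimethylsilane (racemic) | COc1cc(OCOC)cc(OCOC)c1C(O[Si](C)(C)C(C)(C)C)C(=C)C=C
F2 | step 5 | tert-butyl({[2-methoxy-4,6-bis(methoxymethoxy)phenyl][4-(4-methylpent-3-en-1-yl)cyclohexa-1,4-dien-1-yl]methyl}oxy)dimethylsilane (racemic) | COc1cc(OCOC)cc(OCOC)c1C(O[Si](C)(C)C(C)(C)C)C1=CCC(CCC=C(C)C)=CC1
F3 | step 5 | [2-methoxy-4,6-bis(methoxymethoxy)phenyl][4-(4-methylpent-3-en-1-yl)cyclohexa-1,4-dien-1-yl]methanol (racemic) | COc1cc(OCOC)cc(OCOC)c1C(O)C1=CCC(CCC=C(C)C)=CC1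
F4 | step 6 | [2-methoxy-4,6-bis(methoxymethoxy)phenyl][(1S,6S)-4-(4-methylpent-3-en-1-yl)-6-phenylcyclohex-3-en-1-yl]methanone | COc1cc(OCOC)cc(OCOC)c1C(=O)[C@H]1CC=C(CCC=C(C)C)C[C@@H]1c1ccccc1
F5 | step 3 | 1-[2-methoxy-4,6-bis(methoxymethoxy)phenyl]prop-2-yn-1-ol (racemic) | COc1cc(OCOC)cc(OCOC)c1C(O)C#C
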